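**Retrosynthetic overview**

1. Target 11 comes from diacetate 10 by removal of the two aryl acetates (last step).
2. 10 is cut into three components: terminal alkyne 4, Me3Al and aryl chloromethyl ether 8. A one-flask Zr-catalysed syn-methylalumination/aryloxymethylation makes the C2'–C1' bond (vinyl CH to OCH2), the C3'–CH3 bond and the E-trisubstituted C2'=C3' alkene.
3. Enabling feature: the side-chain unit ArO–C1'H2–C2'H=C3'(CH3)–C4'H2. It is an (E)-2-methylalk-1-enyl group (the retron of Me–Al syn addition to the C≡C–H of 4) bonded to an oxygen-bearing CH2, which is an aryloxymethyl cation equivalent (ArOCH2Cl).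
4. 4 comes from (S)-epichlorohydrin by two successive epoxide openings (isopropenyl cuprate, then acetylide), so the C5' carbinol centre is taken from the chiral pool. 8 comes from 2,4,6-trihydroxybenzophenone (4-O-methylthiomethyl ether, diacetate, SO2Cl2).
5. Rings: none is built. Both benzene rings arrive in 5; the only ring formed is the transient oxirane 3, opened in the same flask in step 2.

Key step: step 6

Assumption: (S)-epichlorohydrin and 2,4,6-trihydroxybenzophenone are taken as commercial; the carbinol centre of the target is (S) by CIP analysis, and it maps onto (S)-epichlorohydrin because no bond to that carbon is broken in the route.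

**Step 1**
Reactants: 1 (S)-epichlorohydrin
Product: 2 (S)-1-chloro-4-methylpent-4-en-2-ol
Conditions: isopropenylMgBr (1.2 equiv), CuI (10 mol%), THF, −40 → −20 °C; aqueous quench
Reagents that add atoms: isopropenylmagnesium bromide, C=C(C)[Mg]Br
Why: Copper-catalysed Grignard opening of the epoxide at its unsubstituted carbon (SN2, the C–Cl bond is untouched at low temperature) leaves the C–O stereocentre of 1 intact, so the chlorohydrin should be (S).

**Step 2**
Reactants: 2 (S)-1-chloro-4-methylpent-4-en-2-ol
Product: 4 (S)-2-methylhept-1-en-6-yn-4-ol, via (S)-2-(2-methylallyl)oxirane 3 (not isolated)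
Conditions: HC≡CLi·ethylenediamine (3 equiv), DMSO, 0 °C → rt
Reagents that add atoms: lithium acetylide–ethylenediamine complex, [Li+].[C-]#C.NCCN
Why: The acetylide first acts as base to close the chlorohydrin to the terminal epoxide (intramolecular Williamson reaction), and a further equivalent opens it at the CH2 terminus (SN2 epoxide alkynylation) without touching the stereocentre, so (S) is retained.

**Step 3**
Reactants: 5 2,4,6-trihydroxybenzophenone
Product: 6 {2,6-dihydroxy-4-[(methylsulfanyl)methoxy]phenyl}(phenyl)methanone
Conditions: MeSCH2Cl (1.05 equiv), K2CO3 (1.1 equiv), NaI (cat.), acetone, 0 °C → rt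
Reagents that add atoms: chloromethyl methyl sulfide, CSCCl
Why: Williamson etherification should be selective for the 4-OH, which is para to the benzoyl group, the most acidic phenol, and the only one not held in a hydrogen bond to the carbonyl.

**Step 4**
Reactants: 6 {2,6-dihydroxy-4-[(methylsulfanyl)methoxy]phenyl}(phenyl)methanone
Product: 7 2-benzoyl-5-[(methylsulfanyl)methoxy]-1,3-phenylene diacetate
Conditions: Ac2O, pyridine, DMAP (cat.), CH2Cl2, rt
Reagents that add atoms: acetic anhydride, CC(=O)OC(C)=O
Why: DMAP-catalysed acylation caps both chelated phenols, which removes the acidic protons that would destroy the organoaluminium reagent and deactivates the arene towards the electrophiles of step 5.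

**Step 5**
Reactants: 7 2-benzoyl-5-[(methylsulfanyl)methoxy]-1,3-phenylene diacetate
Product: 8 2-benzoyl-5-(chloromethoxy)-1,3-phenylene diacetate
Conditions: SO2Cl2 (1.05 equiv), CH2Cl2, 0 °C; evaporation; used crude at once
Reagents that add atoms: sulfuryl chloride, O=S(=O)(Cl)Cl
Why: S-chlorination of the O,S-acetal and collapse of the chlorosulfonium ion (the established cleavage of methylthiomethyl aryl ethers to aryl chloromethyl ethers) should give the α-chloro ether, with only volatile by-products and a ring that the acetoxy and benzoyl groups protect from chlorination.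

**Step 6**
Reactants: 4 (S)-2-methylhept-1-en-6-yn-4-ol; 8 2-benzoyl-5-(chloromethoxy)-1,3-phenylene diacetate
Product: 10 2-benzoyl-5-{[(2E,5S)-5-hydroxy-3,7-dimethylocta-2,7-dien-1-yl]oxy}-1,3-phenylene diacetate, via (E)-alkenyldimethylalane 9 (not isolated)
Conditions: 4 (1.3 equiv), Me3Al (3 equiv per 4), Cp2ZrCl2 (20 mol%), CH2Cl2, −20 °C → rt; volatiles and excess Me3Al removed in vacuo; CH2Cl2, then 8 (1.0 equiv), −40 °C → rt; aqueous Rochelle salt
Reagents that add atoms: trimethylaluminium, C[Al](C)C
Why: Proposed new method: Cp2ZrCl2/Me3Al should deliver Me–Al syn across the terminal alkyne of 4 (carried as its dimethylaluminium alkoxide), methyl to the internal and aluminium to the terminal carbon, to give the (E)-alkenylalane 9; after excess Me3Al is stripped off, the Lewis-acidic aluminium abstracts chloride from 8 and the aryloxymethyl oxocarbenium ion pair is captured at the C(sp2)–Al carbon with retention, forming the vinyl CH–CH2O bond. The closest known reaction type is the Zr-catalysed methylalumination of terminal alkynes with in-flask trapping of the alkenylalane by carbon electrophiles such as chloroformates and chloromethyl methyl ether to give (E)-trisubstituted allylic products; new here is an aryl chloromethyl ether that carries a complete functionalised arene. No ring is closed and no stereocentre is created; the (S)-carbinol is not touched. The E geometry follows from syn carbometalation and stereoretentive C–Al substitution, provided the mixture stays at or below room temperature so that chelation-driven E/Z isomerisation of the homopropargylic alkoxide adduct does not start. The step needs Me-to-internal regiochemistry (secured by the terminal alkyne), alkyne over 1,1-disubstituted alkene (isolated alkenes are inert to this catalyst), alkenyl over methyl transfer from aluminium (the sp2 C–Al bond reacts first) and attack at the oxocarbenium carbon in preference to the ketone, the acetates or the alkoxide oxygen (the benzoyl carbonyl is flanked by two ortho-acetoxy groups, the alkoxide oxygen is tied up in an Al–O–Al bridge, and the electrophile is added cold).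

**Step 7**
Reactants: 10 2-benzoyl-5-{[(2E,5S)-5-hydroxy-3,7-dimethylocta-2,7-dien-1-yl]oxy}-1,3-phenylene diacetate
Product: 11 {2,6-dihydroxy-4-[((2E,5S)-5-hydroxy-3,7-dimethylocta-2,7-dien-1-yl)oxy]phenyl}(phenyl)methanone (target)
Conditions: NH3 (7 M in MeOH), 0 °C → rt
Reagents that add atoms: none
Why: Aminolysis of the two aryl acetates, by far the most labile groups present, should free both phenols without affecting the allyl aryl ether, the two alkenes or the carbinol centre.

**Compound list**

1 | (S)-epichlorohydrin [(S)-2-(chloromethyl)oxirane] | ClC[C@@H]1CO1 | starting material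
2 | (S)-1-chloro-4-methylpent-4-en-2-ol | C=C(C)C[C@H](O)CCl | intermediate
3 | (S)-2-(2-methylallyl)oxirane | C=C(C)C[C@H]1CO1 | intermediate
4 | (S)-2-methylhept-1-en-6-yn-4-ol | C=C(C)C[C@H](O)CC#C | intermediate
5 | 2,4,6-trihydroxybenzophenone | O=C(c1ccccc1)c1c(O)cc(O)cc1O | starting material
6 | {2,6-dihydroxy-4-[(methylsulfanyl)methoxy]phenyl}(phenyl)methanone | CSCOc1cc(O)c(C(=O)c2ccccc2)c(O)c1 | intermediate
7 | 2-benzoyl-5-[(methylsulfanyl)methoxy]-1,3-phenylene diacetate | CSCOc1cc(OC(C)=O)c(C(=O)c2ccccc2)c(OC(C)=O)c1 | intermediate
8 | 2-benzoyl-5-(chloromethoxy)-1,3-phenylene diacetate | ClCOc1cc(OC(C)=O)c(C(=O)c2ccccc2)c(OC(C)=O)c1 | intermediate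
9 | [(1E,4S)-4-[(dimethylalumanyl)oxy]-2,6-dimethylhepta-1,6-dien-1-yl]dimethylalumane | C=C(C)C[C@H](O[Al](C)C)C/C(C)=C/[Al](C)C | intermediate
10 | 2-benzoyl-5-{[(2E,5S)-5-hydroxy-3,7-dimethylocta-2,7-dien-1-yl]oxy}-1,3-phenylene diacetate | C=C(C)C[C@H](O)C/C(C)=C/COc1cc(OC(C)=O)c(C(=O)c2ccccc2)c(OC(C)=O)c1 | intermediate
11 | {2,6-dihydroxy-4-[((2E,5S)-5-hydroxy-3,7-dimethylocta-2,7-dien-1-yl)oxy]phenyl}(phenyl)methanone | C=C(C)C[C@H](O)C/C(C)=C/COc1cc(O)c(C(=O)c2ccccc2)c(O)c1 | target

**Step count and risks**

Total steps: 7. Longest linear sequence: 5 steps (steps 3, 4, 5, 6, 7 from 5); the alkyne branch is 2 steps before the convergence.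

Steps most likely to fail:

1. Step 6 (proposed new method). Ionisation of the electron-poor aryl chloromethyl ether by the alane may be slow, so that methyl transfer, attack on the benzoyl or acetate carbonyls, or O-alkylation of the aluminium alkoxide competes with alkenyl transfer. The fallback uses known chemistry, sets out from 4 (with 5) and comes back at 11. Alkyne 4 is methylaluminated as in step 6 to alane 9, which is converted with n-BuLi into lithium butyl(alkenyl)dimethylalanate F1 and trapped with paraformaldehyde (the established hydroxymethylation of alkenylalanates) to give (2E,5S)-3,7-dimethylocta-2,7-diene-1,5-diol F2. A Mitsunobu etherification (PPh3, DIAD, THF, 0 °C) then joins the primary allylic hydroxyl of F2 to the 4-OH of 5 and should give 11 directly. The 4-OH is the most acidic, non-chelated phenol, and the secondary carbinol reacts much more slowly than the primary allylic one.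

2. Step 5. Electrophilic chlorination or sulfenylation of the arene, or hydrolysis of the α-chloro ether during handling, may erode the electrophile before it is used. The fallback reverses the polarity of the one-carbon unit, sets out from 4 and 5 and comes back at 11. Alane 9 from 4 is quenched with iodine to give (4S,6E)-7-iodo-2,6-dimethylhepta-1,6-dien-4-ol F3. Separately, 5 is O-alkylated at its 4-OH with potassium (bromomethyl)trifluoroborate (K2CO3, acetone, reflux) to give potassium [(4-benzoyl-3,5-dihydroxyphenoxy)methyl]trifluoroborate F4. A Suzuki–Miyaura sp2–sp3 coupling of F3 and F4 (Pd(OAc)2, RuPhos, Cs2CO3, dioxane–H2O, 90 °C) forms the same vinyl CH–CH2O bond and should give 11 without protecting groups. This coupling is closely precedented for alkoxymethyltrifluoroborates with aryl halides, not yet with an alkenyl iodide of this kind.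

3. Step 3. Over-alkylation, C-alkylation of the electron-rich ring, or incomplete discrimination between the three phenols may give mixtures. The fallback replaces selective alkylation by selective unmasking, sets out from 5 and comes back at 7. Compound 5 is peracetylated (Ac2O, pyridine) to 2-benzoylbenzene-1,3,5-triyl triacetate F5. The acetate para to the carbonyl is then removed selectively (PhSH, imidazole, NMP, 0 °C; the same selectivity is known for peracetylated flavonoids) to give 2-benzoyl-5-hydroxy-1,3-phenylene diacetate F6. Its single free phenol, on a deactivated ring, is O-alkylated with MeSCH2Cl (K2CO3, NaI, acetone) to give 7.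

**Further compounds**

F1 | step 6 | lithium butyl[(1E,4S)-4-[(dimethylalumanyl)oxy]-2,6-dimethylhepta-1,6-dien-1-yl]dimethylalanate | [Li+].C=C(C)C[C@H](O[Al](C)C)C/C(C)=C/[Al-](C)(C)CCCC
F2 | step 6 | (2E,5S)-3,7-dimethylocta-2,7-diene-1,5-diol | C=C(C)C[C@H](O)C/C(C)=C/CO
F3 | step 5 | (4S,6E)-7-iodo-2,6-dimethylhepta-1,6-dien-4-ol | C=C(C)C[C@H](O)C/C(C)=C/I
F4 | step 5 | potassium [(4-benzoyl-3,5-dihydroxyphenoxy)methyl]trifluoroborate | [K+].F[B-](F)(F)COc1cc(O)c(C(=O)c2ccccc2)c(O)c1
F5 | step 3 | 2-benzoylbenzene-1,3,5-triyl triacetate | CC(=O)Oc1cc(OC(C)=O)c(C(=O)c2ccccc2)c(OC(C)=O)c1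
F6 | step 3 | 2-benzoyl-5-hydroxy-1,3-phenylene diacetate | CC(=O)Oc1cc(O)cc(OC(C)=O)c1C(=O)c1ccccc1
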